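Ring B is cut at C-5–C-6 and C-8–C-9, leaving a ring A block in which the allylic C-5 and the sulfone-acidified C-9 flank the quaternary C-10, and a (Z)-β-metalated acrylate that brings C-6, C-7, C-8 and the silyl-protected hydroxypropyl group. In one pot, a copper-mediated anti-SN2′ alkenylation joins C-6 to C-5, relaying the C-3 ester stereocentre to C-5 (trans ring fusion) and moving the alkene to C-3=C-4, and the C-9 carbanion then acylates the C-8 ester held cis on C-6=C-7. The step exploits the 1,3-disposition of C-5 and C-9 about C-10 in ring A; the new C-3=C-4 alkene later gives the cis-diol.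

Key step: step 8

Remark on numbering: eudesmane numbering is used throughout (ring A = C-1, C-2, C-3, C-4, C-5, C-10; ring B = C-5 to C-10; C-11 = carbinol carbon of the side chain).
Remark (assumption): the sense of induction in steps 2 and 4 is assigned from the accepted models for these catalysts; should either prove opposite, the antipodal catalyst is used.

Step 1
Reactants: 1 methacrolein (2-methylprop-2-enal); 2 thiophenol
Product: 3 rac-2-methyl-3-(phenylsulfanyl)propanal
Conditions: Et3N (cat.), CH2Cl2, 0 °C → rt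
Reagents that add atoms: none
Why: Sulfa-Michael addition of the thiol to the enal; the α-centre forms racemic, which does not matter because it becomes planar in the enamine of step 2.

Step 2
Reactants: 3 rac-2-methyl-3-(phenylsulfanyl)propanal; 4 ethyl vinyl ketone (pent-1-en-3-one)
Product: 6 (4S)-2,4-dimethyl-4-[(phenylsulfanyl)methyl]cyclohex-2-en-1-one, via Michael adduct keto-aldehyde 5 (not isolated)
Conditions: (S)-N-[(4-dodecylphenyl)sulfonyl]pyrrolidine-2-carboxamide (20 mol %), BnNH2 (co-catalyst), ClCH2CH2Cl, 4 Å molecular sieves, rt then 50 °C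
Reagents that add atoms: none
Why: Organocatalytic Robinson-type annulation (enamine Michael addition, then aldol condensation) in which both enantiomers of 3 converge on one enamine and the catalyst-controlled face of attack on 4 should set the quaternary C-10 as S before ring A closes.

Step 3
Reactants: 6 (4S)-2,4-dimethyl-4-[(phenylsulfanyl)methyl]cyclohex-2-en-1-one
Product: 7 (4S)-2,4-dimethyl-4-[(phenylsulfonyl)methyl]cyclohex-2-en-1-one
Conditions: 3-chloroperoxybenzoic acid (2.2 equiv), CH2Cl2, 0 °C
Reagents that add atoms: 3-chloroperoxybenzoic acid, OOC(=O)c1cccc(Cl)c1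
Why: Sulfide-to-sulfone oxidation, which should leave the electron-poor enone alkene untouched and makes C-9 acidic for the key step.

Step 4
Reactants: 7 (4S)-2,4-dimethyl-4-[(phenylsulfonyl)methyl]cyclohex-2-en-1-one
Product: 8 (1R,4S)-2,4-dimethyl-4-[(phenylsulfonyl)methyl]cyclohex-2-en-1-ol (hydroxyl cis to the sulfonylmethyl group)
Conditions: (S)-1-methyl-3,3-diphenyltetrahydro-1H,3H-pyrrolo[1,2-c][1,3,2]oxazaborole (0.2 equiv), BH3·SMe2, THF, −20 °C
Reagents that add atoms: none
Why: Corey–Bakshi–Shibata 1,2-reduction in which the catalyst (α-methyl alkenyl arm as the large group) should set C-3 as R, and any minor enantiomer of 7 should become a separable diastereomer.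

Step 5
Reactants: 8 (1R,4S)-2,4-dimethyl-4-[(phenylsulfonyl)methyl]cyclohex-2-en-1-ol
Product: 9 (1R,4S)-2,4-dimethyl-4-[(phenylsulfonyl)methyl]cyclohex-2-en-1-yl pyridine-2-carboxylate
Conditions: pyridine-2-carboxylic acid, N,N′-dicyclohexylcarbodiimide, 4-(dimethylamino)pyridine (cat.), CH2Cl2, rt
Reagents that add atoms: pyridine-2-carboxylic acid, OC(=O)c1ccccn1
Why: Steglich esterification with retention at C-3, installing the chelating leaving group needed for γ-selective allylic substitution.

Step 6
Reactants: 10 methyl propiolate; 11 acetone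
Product: 13 methyl (2Z)-2-(2-hydroxypropan-2-yl)-3-iodoprop-2-enoate (iodine cis to the ester), via aluminium iodoallenolate 12 (not isolated)
Conditions: Et2AlI, CH2Cl2, 0 °C; acetone, 0 °C → rt; aq. NH4Cl
Reagents that add atoms: diethylaluminium iodide, CC[Al](I)CC
Why: β-Iodo Baylis–Hillman-type reaction in which conjugate addition of iodide gives allenolate 12, whose α-carbon adds to acetone (aldol) and should give the Z isomer under kinetic control at low temperature.

Step 7
Reactants: 13 methyl (2Z)-2-(2-hydroxypropan-2-yl)-3-iodoprop-2-enoate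
Product: 14 methyl (2Z)-3-iodo-2-{2-[(trimethylsilyl)oxy]propan-2-yl}prop-2-enoate
Conditions: Me3SiCl, imidazole, DMF, rt
Reagents that add atoms: chlorotrimethylsilane, C[Si](C)(C)Cl
Why: Silylation of the tertiary alcohol so that no acidic proton is present during the organometallic key step.

Step 8
Reactants: 9 (1R,4S)-2,4-dimethyl-4-[(phenylsulfonyl)methyl]cyclohex-2-en-1-yl pyridine-2-carboxylate; 14 methyl (2Z)-3-iodo-2-{2-[(trimethylsilyl)oxy]propan-2-yl}prop-2-enoate
Product: 19 (4aS,8aS)-3-(2-hydroxypropan-2-yl)-5,8a-dimethyl-1-(phenylsulfonyl)-4a,7,8,8a-tetrahydronaphthalen-2(1H)-one (trans ring fusion; mixture at C-1 of this name, which is C-9), via alkenylmagnesium chloride 15 (not isolated), via alkenylcopper reagent 16 (not isolated), via SN2′ adduct 17 (not isolated), via cyclised silyl ether 18 (not isolated)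
Conditions: 14, iPrMgCl·LiCl, THF, −40 °C; CuBr·SMe2; 9, −40 → 0 °C; LiN(iPr)2 (2.2 equiv), −78 → −20 °C; 1 M HCl, rt
Reagents that add atoms: none
Why: Iodine–magnesium exchange on 14 and transmetalation to monovalent copper give the (Z)-alkenylcopper 16, which displaces the picolinate of 9 in an anti-SN2′ sense (copper-mediated, picolinate-assisted allylic substitution is the closest known reaction type), forming C-5–C-6 and moving the alkene to C-3=C-4 in 17. LiN(iPr)2 then deprotonates the sulfone-activated C-9, and this carbanion attacks the ester carbon C-8, held next to it by the Z-alkene, in an intramolecular Claisen (Dieckmann-type) acylation that closes ring B in the 6-exo-trig mode and ends as the stabilised enolate of the β-keto sulfone. The one lasting new stereocentre, C-5, is controlled by the C-3 ester: the alkenyl group enters anti to the leaving group, which is also the face away from the bulky sulfonylmethyl group on C-10, so H-5 and the C-10 methyl should end up trans, while the centre at C-9 is erased in step 9. The step needs γ- over α-substitution, which the chelating picolinate with the copper reagent secures, and C-9 over C-5 deprotonation, which is secured because the ester has no α-hydrogen and allylic 1,3-strain holds the C-5–H bond in the plane of the enoate. Forming C-5–C-6 first and intermolecularly is essential, since closure of a C-9-tethered chain onto a planar C-5 would give the cis fusion. Acidic work-up cleaves the trimethylsilyl ether 18 to the free tertiary alcohol 19.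

Step 9
Reactants: 19 (4aS,8aS)-3-(2-hydroxypropan-2-yl)-5,8a-dimethyl-1-(phenylsulfonyl)-4a,7,8,8a-tetrahydronaphthalen-2(1H)-one
Product: 20 (4aR,8aR)-3-(2-hydroxypropan-2-yl)-5,8a-dimethyl-4a,7,8,8a-tetrahydronaphthalen-2(1H)-one
Conditions: SmI2 (2.5 equiv), THF–MeOH, −78 °C
Reagents that add atoms: none
Why: Reductive desulfonylation of a β-keto sulfone by single-electron transfer, in which fast C–S cleavage next to the ketyl and protonation of the samarium enolate at C-9 should leave the enone, C-5 and the C-3=C-4 alkene untouched.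

Step 10
Reactants: 20 (4aR,8aR)-3-(2-hydroxypropan-2-yl)-5,8a-dimethyl-4a,7,8,8a-tetrahydronaphthalen-2(1H)-one
Product: 21 (4aR,5S,6R,8aR)-5,6-dihydroxy-3-(2-hydroxypropan-2-yl)-5,8a-dimethyl-4a,5,6,7,8,8a-hexahydronaphthalen-2(1H)-one (3α,4α-diol in eudesmane numbering)
Conditions: OsO4 (2 mol %), N-methylmorpholine N-oxide, acetone–H2O, rt
Reagents that add atoms: N-methylmorpholine N-oxide, C[N+]1([O-])CCOCC1; water, O
Why: Catalytic OsO4 syn-dihydroxylation, which should select the electron-rich C-3=C-4 alkene over the enone and attack the face opposite the axial C-10 methyl, setting C-3 and C-4 together (both hydroxyls α, C-4 methyl β).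

Step 11
Reactants: 21 (4aR,5S,6R,8aR)-5,6-dihydroxy-3-(2-hydroxypropan-2-yl)-5,8a-dimethyl-4a,5,6,7,8,8a-hexahydronaphthalen-2(1H)-one; 22 angelic acid ((2Z)-2-methylbut-2-enoic acid)
Product: 24 (1S,2R,4aR,8aR)-1-hydroxy-7-(2-hydroxypropan-2-yl)-1,4a-dimethyl-6-oxo-1,2,3,4,4a,5,6,8a-octahydronaphthalen-2-yl (2Z)-2-methylbut-2-enoate (CNP0261892.2), via mixed anhydride 23 (not isolated)
Conditions: 22, 2,4,6-trichlorobenzoyl chloride, Et3N, toluene, rt; then 21, 75 °C
Reagents that add atoms: none
Why: Yamaguchi esterification through the mixed anhydride without a nucleophilic catalyst, conditions chosen to avoid angelate-to-tiglate isomerisation, and only the secondary C-3 hydroxyl should react because the other two hydroxyls are tertiary.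

Compound list
1 | methacrolein (2-methylprop-2-enal) | CC(=C)C=O | starting material
2 | thiophenol | Sc1ccccc1 | starting material
3 | rac-2-methyl-3-(phenylsulfanyl)propanal | CC(CSc1ccccc1)C=O | intermediate
4 | ethyl vinyl ketone (pent-1-en-3-one) | CCC(=O)C=C | starting material
5 | (2S)-2-methyl-5-oxo-2-[(phenylsulfanyl)methyl]heptanal | CCC(=O)CC[C@](C)(CSc1ccccc1)C=O | intermediate
6 | (4S)-2,4-dimethyl-4-[(phenylsulfanyl)methyl]cyclohex-2-en-1-one | O=C1CC[C@](C)(CSc2ccccc2)C=C1C | intermediate
7 | (4S)-2,4-dimethyl-4-[(phenylsulfonyl)methyl]cyclohex-2-en-1-one | O=C1CC[C@](C)(CS(=O)(=O)c2ccccc2)C=C1C | intermediate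
8 | (1R,4S)-2,4-dimethyl-4-[(phenylsulfonyl)methyl]cyclohex-2-en-1-ol | O[C@@H]1CC[C@](C)(CS(=O)(=O)c2ccccc2)C=C1C | intermediate
9 | (1R,4S)-2,4-dimethyl-4-[(phenylsulfonyl)methyl]cyclohex-2-en-1-yl pyridine-2-carboxylate | O=C(O[C@@H]1CC[C@](C)(CS(=O)(=O)c2ccccc2)C=C1C)c1ccccn1 | intermediate
10 | methyl propiolate | COC(=O)C#C | starting material
11 | acetone | CC(C)=O | starting material
12 | diethylaluminium 3-iodo-1-methoxypropa-1,2-dien-1-olate | COC(O[Al](CC)CC)=C=CI | intermediate
13 | methyl (2Z)-2-(2-hydroxypropan-2-yl)-3-iodoprop-2-enoate | I/C=C(/C(C)(C)O)C(=O)OC | intermediate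
14 | methyl (2Z)-3-iodo-2-{2-[(trimethylsilyl)oxy]propan-2-yl}prop-2-enoate | I/C=C(/C(C)(C)O[Si](C)(C)C)C(=O)OC | intermediate
15 | chloro[(1Z)-3-methoxy-3-oxo-2-{2-[(trimethylsilyl)oxy]propan-2-yl}prop-1-en-1-yl]magnesium | Cl[Mg]/C=C(/C(C)(C)O[Si](C)(C)C)C(=O)OC | intermediate
16 | [(1Z)-3-methoxy-3-oxo-2-{2-[(trimethylsilyl)oxy]propan-2-yl}prop-1-en-1-yl]copper | [Cu]/C=C(/C(C)(C)O[Si](C)(C)C)C(=O)OC | intermediate
17 | methyl (2Z)-3-{(1S,6S)-2,6-dimethyl-6-[(phenylsulfonyl)methyl]cyclohex-2-en-1-yl}-2-{2-[(trimethylsilyl)oxy]propan-2-yl}prop-2-enoate | COC(=O)/C(C(C)(C)O[Si](C)(C)C)=C\[C@H]1C(C)=CCC[C@]1(C)CS(=O)(=O)c1ccccc1 | intermediate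
18 | (4aS,8aS)-5,8a-dimethyl-1-(phenylsulfonyl)-3-{2-[(trimethylsilyl)oxy]propan-2-yl}-4a,7,8,8a-tetrahydronaphthalen-2(1H)-one | CC1=CCC[C@]2(C)C(S(=O)(=O)c3ccccc3)C(=O)C(C(C)(C)O[Si](C)(C)C)=C[C@@H]12 | intermediate
19 | (4aS,8aS)-3-(2-hydroxypropan-2-yl)-5,8a-dimethyl-1-(phenylsulfonyl)-4a,7,8,8a-tetrahydronaphthalen-2(1H)-one | CC1=CCC[C@]2(C)C(S(=O)(=O)c3ccccc3)C(=O)C(C(C)(C)O)=C[C@@H]12 | intermediate
20 | (4aR,8aR)-3-(2-hydroxypropan-2-yl)-5,8a-dimethyl-4a,7,8,8a-tetrahydronaphthalen-2(1H)-one | CC1=CCC[C@]2(C)CC(=O)C(C(C)(C)O)=C[C@@H]12 | intermediate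
21 | (4aR,5S,6R,8aR)-5,6-dihydroxy-3-(2-hydroxypropan-2-yl)-5,8a-dimethyl-4a,5,6,7,8,8a-hexahydronaphthalen-2(1H)-one | O[C@@H]1CC[C@]2(C)CC(=O)C(C(C)(C)O)=C[C@H]2[C@]1(C)O | intermediate
22 | angelic acid ((2Z)-2-methylbut-2-enoic acid) | C/C=C(/C)C(O)=O | starting material
23 | (2Z)-2-methylbut-2-enoic 2,4,6-trichlorobenzoic anhydride | C/C=C(/C)C(=O)OC(=O)c1c(Cl)cc(Cl)cc1Cl | intermediate
24 | (1S,2R,4aR,8aR)-1-hydroxy-7-(2-hydroxypropan-2-yl)-1,4a-dimethyl-6-oxo-1,2,3,4,4a,5,6,8a-octahydronaphthalen-2-yl (2Z)-2-methylbut-2-enoate | C/C=C(/C)C(=O)O[C@@H]1CC[C@]2(C)CC(=O)C(C(C)(C)O)=C[C@H]2[C@]1(C)O | target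

Total step count: 11. Longest linear sequence: 9 steps (steps 1–5 and 8–11).

Steps most likely to fail

Step 8. Transfer of the α-branched, ester-chelated alkenylcopper to the neopentyl-type C-5 may be too slow, so that substitution at C-3 or simple reduction competes, and the base may then remove the doubly allylic C-5 hydrogen instead of a C-9 hydrogen, which erases the C-5 configuration and stops ring closure. Fallback: the branched side chain is left out of the annulation and attached afterwards. Setting out from 9, the same allylic substitution and base-induced closure are run with the unbranched (Z)-2-(methoxycarbonyl)ethenylcopper made from commercial methyl (2Z)-3-iodoprop-2-enoate, which should give the β-keto sulfone without side chain F1. SmI2 in THF–MeOH removes the sulfone to give the dienone F2. Me2AlSPh adds its thiolate to C-6 and the aluminium enolate is trapped at C-7 with acetone (thio-Michael/aldol sequence) to give the β-phenylthio aldol F3. Oxidation with NaIO4 and thermal sulfoxide elimination restore the C-6=C-7 bond, and the route is rejoined at 20.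

Step 2. Loss of thiophenolate from the enamine (retro-sulfa-Michael) and poor facial discrimination between the methyl and phenylthiomethyl arms may erode yield and enantiopurity. Fallback: a stoichiometric chiral auxiliary replaces the catalyst. Setting out from 3, condensation with 1-phenylethylamine (whichever enantiomer gives the 2S centre of 5) gives the imine F4; its secondary enamine tautomer adds to 4 in an aza-ene-type Michael addition, mild aqueous acid releases keto-aldehyde 5, and base-mediated aldol condensation returns to the route at 6.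

Step 6. The aluminium allenolate may add only sluggishly to a ketone, so that protonation to the simple β-iodoacrylate and oligomerisation take over. Fallback: the tertiary carbinol is built in two stages from an aldehyde. Setting out from 10, the iodide-triggered aldol is run with acetaldehyde (MgI2, CH2Cl2) to give the secondary alcohol F5; Dess–Martin oxidation gives the methyl ketone F6; and MeTi(OiPr)3, which adds to the ketone but not to the ester or the β-iodoenoate, returns to the route at 13.

Further compounds
F1 | step 8 | (4aS,8aS)-5,8a-dimethyl-1-(phenylsulfonyl)-4a,7,8,8a-tetrahydronaphthalen-2(1H)-one | CC1=CCC[C@]2(C)C(S(=O)(=O)c3ccccc3)C(=O)C=C[C@@H]12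
F2 | step 8 | (4aR,8aR)-5,8a-dimethyl-4a,7,8,8a-tetrahydronaphthalen-2(1H)-one | CC1=CCC[C@]2(C)CC(=O)C=C[C@@H]12
F3 | step 8 | (4aR,8aR)-3-(2-hydroxypropan-2-yl)-5,8a-dimethyl-4-(phenylsulfanyl)-3,4,4a,7,8,8a-hexahydronaphthalen-2(1H)-one (mixture at C-3 and C-4) | CC1=CCC[C@]2(C)CC(=O)C(C(C)(C)O)C(Sc3ccccc3)[C@@H]12
F4 | step 2 | 2-methyl-N-(1-phenylethyl)-3-(phenylsulfanyl)propan-1-imine (the structure does not show the hand of the auxiliary) | CC(N=CC(C)CSc1ccccc1)c1ccccc1
F5 | step 6 | methyl (2Z)-2-(1-hydroxyethyl)-3-iodoprop-2-enoate (racemic) | I/C=C(/C(C)O)C(=O)OC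
F6 | step 6 | methyl (2Z)-2-acetyl-3-iodoprop-2-enoate | I/C=C(/C(C)=O)C(=O)OC
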